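# Design of a synthesis of (2R,3R,3aR,5R)-3a-allyl-5-methoxy-3-methyl-2-(3,4,5-trimethoxyphenyl)-3,3a,4,5-tetrahydrobenzofuran-6(2H)-one (25)

Benzofuran numbering is used throughout: O1, C2 (aryl), C3 (methyl), C3a (allyl), C4, C5 (methoxy), C6 (ketone), C7, C7a. Ring A is the carbocycle, ring B the furan ring, Ar is 3,4,5-trimethoxyphenyl.

## The problem

The target 25 is a 3,3a,4,5-tetrahydrobenzofuran-6(2H)-one: ring A carries the vinylogous ester O1–C7a=C7–C6(=O), ring B is the tetrahydrofuran O1–C2–C3–C3a–C7a, and the rings share the C3a–C7a bond. Four stereocentres must be delivered as (2R,3R,3aR,5R): the aryl group at C2 is trans to the methyl group at C3, the methyl group is cis to the allyl group on the quaternary carbon C3a, and the allyl group is trans to the methoxy group at C5. C3a is the hard centre, because it is quaternary, carries a terminal alkene that rules out hydrogenation or hydroboration anywhere in the route, and lies between stereocentres on both sides. Once set it can direct C3 (1,2-relationship) and, through C3, C2, while C5 is the one centre that can come from the chiral pool and induce C3a (1,3-relationship across C4). Several groups are fragile: C5 is α to the C6 carbonyl and can epimerise, the C2–O1 bond is benzylic to an electron-rich arene and is also the leaving-group bond of a vinylogous ester, so strong acid can ionise it, and any open-chain precursor with the allyl group on an enone β-carbon has a doubly allylic methylene that strong base would isomerise. The feature that opens the problem is the oxidation pattern around C3a: C7a is a carbonyl-level carbon bonded to C3a, and C3a is β to the oxygenated carbon C2, so C7a and C2 stand in a 1,4-dicarbonyl relationship through C3a–C3. Read backwards, an acyl unit at C7a has added to the β-carbon C3a of the aryl enone C3a=C3–C2(=O)Ar, an umpoled conjugate addition that a nucleophilic acyl radical can perform even on a fully substituted acceptor carbon. Because C7a is tied to C3a through C7–C6–C5–C4, this addition is a 6-exo closure that forms ring A and the quaternary centre at once, with the C5 methoxy group already on the forming ring.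

## Retrosynthesis

**O1–C7a (25 ⇒ 23).** The enol ether bond of the vinylogous ester is cut first, giving the hydroxy dione 23. The neighbouring cut, O1–C2, would make the configuration of C2 depend on substitution at an ionisable benzylic carbon and would invite C-alkylation by C7. Cutting O1–C7a leaves the C2–O bond untouched, so C2 can be set by a ketone reduction and carried into the ring with retention through hemiketal 24. Only the C7a carbonyl is within reach of the C2 hydroxyl, so the closure has no regiochemical choice, and it asks only for mild acid.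

**Oxidation level at C2 and C6 (23 ⇒ 22 ⇒ 21).** The C2 carbinol comes from the aryl ketone of trione 22, and 22 from the C6 ethylene ketal 21. Once the ketal is removed, the cyclohexane-1,3-dione is an enolisable acid that can be parked as its enolate, leaving the aryl ketone as the only reducible carbonyl. The forward reduction must be Felkin–Anh selective, with the quaternary carbon C3a as the large group; this gives the (2R) carbinol needed for a trans C2/C3 pair.

**C3a–C7a (21 ⇒ 20), the strategic cut.** Disconnecting C3a–C7a opens ring A and removes two stereocentres (C3a, C3) at once. The precursor 20 is an acyclic chain with a single stereocentre (C5), an aryl enone C3a=C3–C2(=O)Ar and a Se-phenyl selenoester at C7a. Other cuts at the quaternary carbon are worse: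
- C3a–allyl would require regiocontrolled enolate alkylation between C3a and C7.
- C3–C3a would require displacement at a secondary α-halo propiophenone.
- Neither uses C5 for induction.

The forward step must favour 6-exo cyclisation of the acyl radical over its reduction or loss of CO, and must select one face of C3a under the influence of C5. C6 is kept as an sp3 ketal so that the acyl radical is not a β-keto acyl radical, which would lose CO to a stabilised radical.

**C7a carboxyl and C6–C7 (20 ⇒ 19 ⇒ 18 ⇒ 17 ⇒ 12 + 15).** The selenoester is made last from acid 19, because it is an acylating agent. Acid 19 is released from allyl ester 18 with zerovalent palladium under neutral conditions, since hydroxide would threaten the doubly allylic methylene. Ketal 18 comes from β-keto ester 17. The C6–C7 bond is cut by a Masamune–Claisen condensation of acid 12 with the magnesium salt of allyl hydrogen malonate 15 (itself from Meldrum's acid 13 and allyl alcohol 14). A lithium ester enolate would make the same bond but would deprotonate the γ-position of the enone; the magnesium malonate route is neutral.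

**C6 oxidation level (12 ⇒ 11 ⇒ 10).** Acid 12 is traced to primary alcohol 11 and its trityl ether 10. C6 must travel as an ether through the organometallic steps that build the enone and is oxidised only afterwards.

**The tetrasubstituted alkene (10 ⇒ 9 ⇒ 6 + 7 + methyl).** The C3–CH3 and C3a–allyl bonds are cut together across an alkyne C3≡C3a. The C2 carbinol of propargylic alcohol 6 directs an anti-carbomagnesiation: methyl adds to C3 and magnesium is held on C3a in the five-membered chelate 8, so allyl bromide 7 enters cis to the carbinol carbon, giving the (E) alkene of 9; oxidation then gives 10. The obvious neighbour, an enol triflate of a 2-methyl-1,3-diketone coupled with an allylstannane, has no control over which carbonyl oxygen is sulfonylated. The β-keto ester variant of that idea needs four further steps to turn the ester into the aryl ketone. The alkyne route reaches the enone in three steps from 4 with geometry fixed by mechanism.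

**C2–C3 (6 ⇒ 4 + 5).** Propargylic alcohol 6 is the adduct of the lithium acetylide of 4 and 3,4,5-trimethoxybenzaldehyde 5. The carbinol configuration is irrelevant, since it is oxidised.

**C3a–C4 and the source of C5 (4 ⇒ 3 ⇒ 1 + 2).** Alkyne 4 is the methyl ether of homopropargylic alcohol 3, which arises by opening (R)-trityl glycidyl ether 1 with lithium acetylide 2 at the unsubstituted carbon. The epoxide oxygen becomes the C5 methoxy oxygen and no bond to the stereocentre is broken. A four-carbon hydroxy diacid from the chiral pool could also supply C5, but its two carboxyl termini would have to be told apart; the glycidyl ether has C4 and C6 differentiated from the start.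

## Roads not taken

**Alternative 1: Diels–Alder assembly of ring A.** The cut is C4–C5 plus C3a–C7a. The diene 1,4-dimethoxy-1,3-bis(trimethylsilyloxy)buta-1,3-diene A1 would add to the dienophile 3-methylidenehex-5-en-2-one A2 under a chiral oxazaborolidinium Lewis acid. Acidic work-up would give the vinylogous methyl ester (4S,6R)-4-acetyl-4-allyl-3,6-dimethoxycyclohex-2-en-1-one A3.
- Merits: ring A, the quaternary centre, the C5 methoxy group and the vinylogous ester arise in one convergent step from two small achiral pieces, and the catalyst, not a remote stereocentre, fixes C3a. In these respects it is better than the chosen plan, which needs thirteen steps before ring A closes and relies on 1,3-induction.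
- Weak points: A1 is a sensitive, fourfold oxygenated diene of uncertain geometry. A2 is an α-branched vinyl ketone, a sluggish dienophile whose endo/exo preference decides C5 against C3a. Most of all, A3 carries only an acetyl group where C3, C2 and the aryl ring are needed. The aryl-bearing carbon would have to be joined to a hindered ketone next to the quaternary centre in the presence of the vinylogous ester, and both C3 and C2 would then be set without a clear control element.
- Comparison: the chosen plan is longer to ring A, but at the moment C3a is made, all carbons of ring B are attached and C2 is already at the ketone level, so three functional-group steps finish the molecule.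

**Alternative 2: Phenoxide para-alkylation with dearomatisation.** The cut is C3–C3a. The C6 phenoxide of the aryl ether (1S,2R)-1-[5-hydroxy-4-methoxy-2-allylphenoxy]-1-(3,4,5-trimethoxyphenyl)propan-2-yl methanesulfonate A4 would displace the secondary mesylate with its para carbon C3a. This closes ring B and gives the cross-conjugated dienone (2R,3R,3aS)-3a-allyl-5-methoxy-3-methyl-2-(3,4,5-trimethoxyphenyl)-3,3a-dihydrobenzofuran-6(2H)-one A5.
- Merits: this is the shortest road; the starting materials are aromatic; the C2/C3 pair comes from stereospecific chemistry (inversion at C3); ring B and the quaternary centre form together. On step count and on C2/C3 control it beats the chosen plan.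
- Weak points: the tether is attached at C7a, next to the attacking carbon, so the closure is formally a 5-(enolendo)-exo-tet alkylation with poor orbital alignment. E2 loss of the mesylate toward the benzylic C2–H and O-alkylation compete. A5 still needs a chemoselective conjugate reduction of the C4=C5 methoxy enone in the presence of the vinylogous ester and the allyl group, and C5 would be set only at the final protonation.
- Comparison: the chosen plan closes its ring in a stereoelectronically allowed 6-exo-trig mode, has no elimination-prone sulfonate, and has C5 fixed from the first step.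

**Alternative 3: Desymmetrising oxa-Michael closure.** The cut is O1–C7a. The dienone 4-[(1R,2R)-1-hydroxy-1-(3,4,5-trimethoxyphenyl)propan-2-yl]-4-allylcyclohexa-2,5-dien-1-one A6 would close with K2CO3 in methanol by 5-exo-trig addition of the C2 hydroxyl to one of the two diastereotopic enone arms. The product is the cis-fused (2R,3R,3aR,7aR)-3a-allyl-3-methyl-2-(3,4,5-trimethoxyphenyl)-3,3a,7,7a-tetrahydrobenzofuran-6(2H)-one A7.
- Merits: the key step is the simplest of all; the quaternary carbon is built on an achiral symmetric ring; and C3a becomes stereogenic only in a reversible, mild closure governed by the adjacent C3. In ease of the key step and in the length of the route to the bicycle it is better than the chosen plan.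
- Weak points: the choice between the two arms rests on a small difference (methyl against hydrogen at C3) under thermodynamic control. A7 has the wrong oxidation pattern: it lacks the C5 methoxy group, has C4=C5 where C4H2–C5H(OMe) is needed, and has an sp3 C7a where the enol ether C7=C7a is needed. Repairing this needs several redox steps on a β-alkoxy ketone prone to retro-Michael opening, and C5 would be set late without a control element.
- Comparison: the chosen plan has the longer build-up, but its cyclisation product already has C5 stereodefined and C6 and C7a at the carbonyl level.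

Key step: step 13

Remark (assumption): the enone of 20 is taken as the (E) isomer (allyl cis to the aroyl group) that step 4 delivers; the geometry is not decisive, because the C3 radical formed in the key step is planar.

## Route

Step 1
Reactants: 1 (2R)-2-[(triphenylmethoxy)methyl]oxirane; 2 lithium acetylide ethylenediamine complex
Product: 3 (2R)-1-(triphenylmethoxy)pent-4-yn-2-ol
Conditions: LiC≡CH·H2NCH2CH2NH2, DMSO, rt; then H2O
Reagents that add atoms: none
Why: Epoxide ring opening by an alkynyl anion (SN2) at the unsubstituted carbon forms C3a–C4; no bond to the stereocentre is touched, so C5 keeps the configuration of the glycidyl ether.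

Step 2
Reactants: 3 (2R)-1-(triphenylmethoxy)pent-4-yn-2-ol
Product: 4 (2R)-2-methoxy-1-(triphenylmethoxy)pent-4-yne
Conditions: NaH, MeI, THF, 0 °C → rt
Reagents that add atoms: iodomethane, CI
Why: Williamson ether synthesis on the secondary alkoxide installs the C5 methoxy group; a trityl ether cannot migrate to the neighbouring alkoxide, and the terminal alkyne is not methylated under these conditions.

Step 3
Reactants: 4 (2R)-2-methoxy-1-(triphenylmethoxy)pent-4-yne; 5 3,4,5-trimethoxybenzaldehyde
Product: 6 (5R)-5-methoxy-6-(triphenylmethoxy)-1-(3,4,5-trimethoxyphenyl)hex-2-yn-1-ol (both C1 epimers)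
Conditions: n-BuLi, THF, −78 °C; then 5, −78 → 0 °C; H2O
Reagents that add atoms: none
Why: Addition of a lithium acetylide to an aldehyde forms C2–C3; the carbinol centre is formed unselectively and is removed by oxidation in step 5.

Step 4
Reactants: 6 (5R)-5-methoxy-6-(triphenylmethoxy)-1-(3,4,5-trimethoxyphenyl)hex-2-yn-1-ol; 7 3-bromoprop-1-ene
Product: 9 (2E)-3-[(2R)-2-methoxy-3-(triphenylmethoxy)propyl]-2-methyl-1-(3,4,5-trimethoxyphenyl)hexa-2,5-dien-1-ol (both C1 epimers), via cyclic alkenylmagnesium alkoxide 8 (not isolated)
Conditions: MeMgBr (excess), CuI (cat.), THF, 0 °C → rt; then 7, 0 °C → rt; aq NH4Cl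
Reagents that add atoms: methylmagnesium bromide, C[Mg]Br
Why: Copper-catalysed anti-carbomagnesiation of a propargylic alkoxide puts methyl on the alkoxide-proximal carbon C3 and magnesium on C3a within the five-membered chelate 8. Copper-mediated allylation of this alkenylmagnesium with retention places the allyl group cis to the carbinol carbon, which fixes the (E) geometry.

Step 5
Reactants: 9 (2E)-3-[(2R)-2-methoxy-3-(triphenylmethoxy)propyl]-2-methyl-1-(3,4,5-trimethoxyphenyl)hexa-2,5-dien-1-ol
Product: 10 (2E)-3-[(2R)-2-methoxy-3-(triphenylmethoxy)propyl]-2-methyl-1-(3,4,5-trimethoxyphenyl)hexa-2,5-dien-1-one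
Conditions: Dess–Martin periodinane, pyridine, CH2Cl2, 0 °C → rt
Reagents that add atoms: none
Why: Dess–Martin oxidation of the allylic, benzylic alcohol removes the undefined carbinol centre and creates the aryl enone acceptor; the buffered, non-basic conditions leave the skipped diene and the trityl ether alone.

Step 6
Reactants: 10 (2E)-3-[(2R)-2-methoxy-3-(triphenylmethoxy)propyl]-2-methyl-1-(3,4,5-trimethoxyphenyl)hexa-2,5-dien-1-one
Product: 11 (2E)-3-[(2R)-3-hydroxy-2-methoxypropyl]-2-methyl-1-(3,4,5-trimethoxyphenyl)hexa-2,5-dien-1-one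
Conditions: TsOH·H2O (cat.), MeOH/CH2Cl2, rt
Reagents that add atoms: none
Why: Acid-catalysed methanolysis of the trityl ether (SN1 at the trityl carbon) frees the C6 hydroxyl; the hindered tetrasubstituted enone does not take up methanol or the new hydroxyl.

Step 7
Reactants: 11 (2E)-3-[(2R)-3-hydroxy-2-methoxypropyl]-2-methyl-1-(3,4,5-trimethoxyphenyl)hexa-2,5-dien-1-one
Product: 12 (2R,4E)-2-methoxy-5-methyl-6-oxo-4-(prop-2-en-1-yl)-6-(3,4,5-trimethoxyphenyl)hex-4-enoic acid
Conditions: TEMPO (cat.), PhI(OAc)2, MeCN/H2O, rt
Reagents that add atoms: water, O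
Why: Oxoammonium (TEMPO) oxidation of the primary alcohol through the aldehyde hydrate to the carboxylic acid; the near-neutral medium spares the alkenes and does not epimerise the α-methoxy centre C5.

Step 8
Reactants: 13 2,2-dimethyl-1,3-dioxane-4,6-dione (Meldrum's acid); 14 prop-2-en-1-ol
Product: 15 3-oxo-3-(prop-2-en-1-yloxy)propanoic acid (allyl hydrogen malonate)
Conditions: toluene, 100 °C
Reagents that add atoms: none
Why: Alcoholysis of Meldrum's acid opens the ring with loss of acetone and gives the malonic half ester needed for the next step.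

Step 9
Reactants: 12 (2R,4E)-2-methoxy-5-methyl-6-oxo-4-(prop-2-en-1-yl)-6-(3,4,5-trimethoxyphenyl)hex-4-enoic acid; 15 3-oxo-3-(prop-2-en-1-yloxy)propanoic acid
Product: 17 prop-2-en-1-yl (4R,6E)-4-methoxy-7-methyl-3,8-dioxo-6-(prop-2-en-1-yl)-8-(3,4,5-trimethoxyphenyl)oct-6-enoate, via acyl imidazolide 16 (not isolated)
Conditions: 1,1'-carbonyldiimidazole, THF, rt; then 15, MgCl2, Et3N, THF/MeCN, rt
Reagents that add atoms: 1,1'-carbonyldiimidazole, O=C(n1ccnc1)n1ccnc1 (its imidazolyl group is held only by intermediate 16)
Why: Masamune–Claisen condensation: the magnesium enolate of the malonate half ester is acylated by imidazolide 16 and loses CO2, forming C6–C7. No strong base is present, so the C5 centre and the doubly allylic methylene of the enone are not disturbed.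

Step 10
Reactants: 17 prop-2-en-1-yl (4R,6E)-4-methoxy-7-methyl-3,8-dioxo-6-(prop-2-en-1-yl)-8-(3,4,5-trimethoxyphenyl)oct-6-enoate
Product: 18 prop-2-en-1-yl {2-[(1R,3E)-1-methoxy-4-methyl-5-oxo-3-(prop-2-en-1-yl)-5-(3,4,5-trimethoxyphenyl)pent-3-en-1-yl]-1,3-dioxolan-2-yl}acetate
Conditions: Me3SiOCH2CH2OSiMe3, Me3SiOTf (cat.), CH2Cl2, −78 → −20 °C; pyridine quench
Reagents that add atoms: 1,2-bis(trimethylsilyloxy)ethane, C[Si](C)(C)OCCO[Si](C)(C)C
Why: Noyori ketalisation converts the C6 ketone of the β-keto ester into the dioxolane at low temperature; the conjugated, fully substituted aryl ketone is too hindered and too electron-rich to compete.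

Step 11
Reactants: 18 prop-2-en-1-yl {2-[(1R,3E)-1-methoxy-4-methyl-5-oxo-3-(prop-2-en-1-yl)-5-(3,4,5-trimethoxyphenyl)pent-3-en-1-yl]-1,3-dioxolan-2-yl}acetate
Product: 19 {2-[(1R,3E)-1-methoxy-4-methyl-5-oxo-3-(prop-2-en-1-yl)-5-(3,4,5-trimethoxyphenyl)pent-3-en-1-yl]-1,3-dioxolan-2-yl}acetic acid
Conditions: Pd(PPh3)4 (cat.), morpholine, THF, rt
Reagents that add atoms: none
Why: Tsuji–Trost deallylation: zerovalent palladium ionises only the allyl ester, and morpholine traps the π-allyl fragment. The C-allyl group is not an allylic electrophile, and the ketal and enone see neither acid nor hydroxide.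

Step 12
Reactants: 19 {2-[(1R,3E)-1-methoxy-4-methyl-5-oxo-3-(prop-2-en-1-yl)-5-(3,4,5-trimethoxyphenyl)pent-3-en-1-yl]-1,3-dioxolan-2-yl}acetic acid
Product: 20 Se-phenyl {2-[(1R,3E)-1-methoxy-4-methyl-5-oxo-3-(prop-2-en-1-yl)-5-(3,4,5-trimethoxyphenyl)pent-3-en-1-yl]-1,3-dioxolan-2-yl}ethaneselenoate
Conditions: PhSeSePh, Bu3P, CH2Cl2, rt
Reagents that add atoms: diphenyl diselenide, c1ccc(cc1)[Se][Se]c1ccccc1
Why: Phosphine-mediated selenoesterification: the acyloxyphosphonium ion formed from the acid is attacked by benzeneselenolate, giving the acyl radical precursor under neutral conditions.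

Step 13
Reactants: 20 Se-phenyl {2-[(1R,3E)-1-methoxy-4-methyl-5-oxo-3-(prop-2-en-1-yl)-5-(3,4,5-trimethoxyphenyl)pent-3-en-1-yl]-1,3-dioxolan-2-yl}ethaneselenoate
Product: 21 (8R,10R)-10-methoxy-8-[(2R)-1-oxo-1-(3,4,5-trimethoxyphenyl)propan-2-yl]-8-(prop-2-en-1-yl)-1,4-dioxaspiro[4.5]decan-7-one
Conditions: (Me3Si)3SiH, AIBN, benzene, 80 °C, syringe-pump addition, high dilution
Reagents that add atoms: none
Why: Radical conjugate cyclisation of an acyl radical; the closest known reaction type is the stannane- or silane-mediated cyclisation of acyl radicals from Se-phenyl selenoesters onto enones and enoates. The silyl radical abstracts the phenylselanyl group of 20, the nucleophilic σ-type acyl radical at C7a adds to the electron-poor β-carbon C3a of the aryl enone and forms C3a–C7a, and the delocalised α-aroyl radical at C3 takes hydrogen from the silane and carries the chain. Ring A closes in the 6-exo-trig mode through a chair transition state; the 7-endo path to C3 is disfavoured by polarity. C3a is controlled by C5: with the methoxy group and the bulky C(Me)COAr terminus both equatorial, the allyl group is axial and ends trans to the methoxy group. C3 is set when the silane delivers hydrogen to the planar radical next to the new quaternary centre (1,2-induction from C3a); this is the less predictable centre, and because it is α to the aryl ketone it can be equilibrated by enolisation if needed. The step needs cyclisation to outrun hydrogen transfer to the acyl radical and loss of CO from it. This is secured by the slow donor (Me3Si)3SiH kept dilute by syringe pump, by the primary nature of the acyl radical, and by the sp3 ketal at C6, which denies a stabilised radical after CO loss. The alkene geometry of 20 does not affect the outcome, since the C3 radical is planar.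

Step 14
Reactants: 21 (8R,10R)-10-methoxy-8-[(2R)-1-oxo-1-(3,4,5-trimethoxyphenyl)propan-2-yl]-8-(prop-2-en-1-yl)-1,4-dioxaspiro[4.5]decan-7-one
Product: 22 (4R,6R)-6-methoxy-4-[(2R)-1-oxo-1-(3,4,5-trimethoxyphenyl)propan-2-yl]-4-(prop-2-en-1-yl)cyclohexane-1,3-dione
Conditions: 1 M aq HCl, THF, rt, short reaction time
Reagents that add atoms: water, O
Why: Acid-catalysed ketal hydrolysis, helped by the β-carbonyl at C7a, releases the enolisable 1,3-dione. Dilute acid at room temperature should be too mild for Paal–Knorr-type cyclodehydration onto the aryl ketone or for enolisation toward C5.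

Step 15
Reactants: 22 (4R,6R)-6-methoxy-4-[(2R)-1-oxo-1-(3,4,5-trimethoxyphenyl)propan-2-yl]-4-(prop-2-en-1-yl)cyclohexane-1,3-dione
Product: 23 (4R,6R)-4-[(1R,2R)-1-hydroxy-1-(3,4,5-trimethoxyphenyl)propan-2-yl]-6-methoxy-4-(prop-2-en-1-yl)cyclohexane-1,3-dione
Conditions: NaOMe (1 equiv), MeOH, 0 °C; then NaBH4, 0 °C → rt; AcOH
Reagents that add atoms: none
Why: Borohydride reduction with the 1,3-dione parked as its sodium enolate, which hydride does not attack, so only the aryl ketone reacts. Felkin–Anh addition anti to the quaternary carbon C3a, with the methyl group on the carbonyl-oxygen side, sets C2 as (R), the configuration that becomes trans to the C3 methyl group.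

Step 16
Reactants: 23 (4R,6R)-4-[(1R,2R)-1-hydroxy-1-(3,4,5-trimethoxyphenyl)propan-2-yl]-6-methoxy-4-(prop-2-en-1-yl)cyclohexane-1,3-dione
Product: 25 (2R,3R,3aR,5R)-5-methoxy-3-methyl-3a-(prop-2-en-1-yl)-2-(3,4,5-trimethoxyphenyl)-3,3a,4,5-tetrahydro-1-benzofuran-6(2H)-one, via cyclic hemiketal 24 (not isolated)
Conditions: PPTS (cat.), 4 Å molecular sieves, benzene, 50 °C
Reagents that add atoms: none
Why: Dehydrative vinylogous ester formation: the C2 hydroxyl adds to the C7a carbonyl (5-exo-trig) and hemiketal 24 loses water toward C7. The C2–O bond is never broken, so C2 is carried with retention, and the weak acid avoids benzylic ionisation and epimerisation at C5.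

## Compound list

1 | (2R)-2-[(triphenylmethoxy)methyl]oxirane, (R)-trityl glycidyl ether | C(OC(c1ccccc1)(c1ccccc1)c1ccccc1)[C@H]1CO1 | starting material
2 | lithium acetylide ethylenediamine complex | [Li+].[C-]#C.NCCN | starting material
3 | (2R)-1-(triphenylmethoxy)pent-4-yn-2-ol | C#CC[C@@H](O)COC(c1ccccc1)(c1ccccc1)c1ccccc1 | intermediate
4 | (2R)-2-methoxy-1-(triphenylmethoxy)pent-4-yne | C#CC[C@@H](OC)COC(c1ccccc1)(c1ccccc1)c1ccccc1 | intermediate
5 | 3,4,5-trimethoxybenzaldehyde | COc1cc(C=O)cc(OC)c1OC | starting material
6 | (5R)-5-methoxy-6-(triphenylmethoxy)-1-(3,4,5-trimethoxyphenyl)hex-2-yn-1-ol, both C1 epimers | COc1cc(C(O)C#CC[C@@H](OC)COC(c2ccccc2)(c2ccccc2)c2ccccc2)cc(OC)c1OC | intermediate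
7 | 3-bromoprop-1-ene (allyl bromide) | C=CCBr | starting material
8 | 3-[(2R)-2-methoxy-3-(triphenylmethoxy)propyl]-4-methyl-5-(3,4,5-trimethoxyphenyl)-2,5-dihydro-1,2-oxamagnesole (cyclic alkenylmagnesium alkoxide, drawn without further ligands on magnesium) | CC1=C(C[C@@H](OC)COC(c2ccccc2)(c2ccccc2)c2ccccc2)[Mg]OC1c1cc(OC)c(OC)c(OC)c1 | intermediate (not isolated)
9 | (2E)-3-[(2R)-2-methoxy-3-(triphenylmethoxy)propyl]-2-methyl-1-(3,4,5-trimethoxyphenyl)hexa-2,5-dien-1-ol, both C1 epimers | C=CC/C(C[C@@H](OC)COC(c1ccccc1)(c1ccccc1)c1ccccc1)=C(/C)C(O)c1cc(OC)c(OC)c(OC)c1 | intermediate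
10 | (2E)-3-[(2R)-2-methoxy-3-(triphenylmethoxy)propyl]-2-methyl-1-(3,4,5-trimethoxyphenyl)hexa-2,5-dien-1-one | C=CC/C(C[C@@H](OC)COC(c1ccccc1)(c1ccccc1)c1ccccc1)=C(/C)C(=O)c1cc(OC)c(OC)c(OC)c1 | intermediate
11 | (2E)-3-[(2R)-3-hydroxy-2-methoxypropyl]-2-methyl-1-(3,4,5-trimethoxyphenyl)hexa-2,5-dien-1-one | C=CC/C(C[C@@H](OC)CO)=C(/C)C(=O)c1cc(OC)c(OC)c(OC)c1 | intermediate
12 | (2R,4E)-2-methoxy-5-methyl-6-oxo-4-(prop-2-en-1-yl)-6-(3,4,5-trimethoxyphenyl)hex-4-enoic acid | C=CC/C(C[C@@H](OC)C(=O)O)=C(/C)C(=O)c1cc(OC)c(OC)c(OC)c1 | intermediate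
13 | 2,2-dimethyl-1,3-dioxane-4,6-dione (Meldrum's acid) | CC1(C)OC(=O)CC(=O)O1 | starting material
14 | prop-2-en-1-ol (allyl alcohol) | C=CCO | starting material
15 | 3-oxo-3-(prop-2-en-1-yloxy)propanoic acid (allyl hydrogen malonate) | C=CCOC(=O)CC(=O)O | intermediate
16 | (2R,4E)-1-(1H-imidazol-1-yl)-2-methoxy-5-methyl-4-(prop-2-en-1-yl)-6-(3,4,5-trimethoxyphenyl)hex-4-ene-1,6-dione (acyl imidazolide) | C=CC/C(C[C@@H](OC)C(=O)n1ccnc1)=C(/C)C(=O)c1cc(OC)c(OC)c(OC)c1 | intermediate (not isolated)
17 | prop-2-en-1-yl (4R,6E)-4-methoxy-7-methyl-3,8-dioxo-6-(prop-2-en-1-yl)-8-(3,4,5-trimethoxyphenyl)oct-6-enoate | C=CC/C(C[C@@H](OC)C(=O)CC(=O)OCC=C)=C(/C)C(=O)c1cc(OC)c(OC)c(OC)c1 | intermediate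
18 | prop-2-en-1-yl {2-[(1R,3E)-1-methoxy-4-methyl-5-oxo-3-(prop-2-en-1-yl)-5-(3,4,5-trimethoxyphenyl)pent-3-en-1-yl]-1,3-dioxolan-2-yl}acetate | C=CC/C(C[C@@H](OC)C1(CC(=O)OCC=C)OCCO1)=C(/C)C(=O)c1cc(OC)c(OC)c(OC)c1 | intermediate
19 | {2-[(1R,3E)-1-methoxy-4-methyl-5-oxo-3-(prop-2-en-1-yl)-5-(3,4,5-trimethoxyphenyl)pent-3-en-1-yl]-1,3-dioxolan-2-yl}acetic acid | C=CC/C(C[C@@H](OC)C1(CC(=O)O)OCCO1)=C(/C)C(=O)c1cc(OC)c(OC)c(OC)c1 | intermediate
20 | Se-phenyl {2-[(1R,3E)-1-methoxy-4-methyl-5-oxo-3-(prop-2-en-1-yl)-5-(3,4,5-trimethoxyphenyl)pent-3-en-1-yl]-1,3-dioxolan-2-yl}ethaneselenoate | C=CC/C(C[C@@H](OC)C1(CC(=O)[Se]c2ccccc2)OCCO1)=C(/C)C(=O)c1cc(OC)c(OC)c(OC)c1 | intermediate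
21 | (8R,10R)-10-methoxy-8-[(2R)-1-oxo-1-(3,4,5-trimethoxyphenyl)propan-2-yl]-8-(prop-2-en-1-yl)-1,4-dioxaspiro[4.5]decan-7-one | C=CC[C@]1([C@@H](C)C(=O)c2cc(OC)c(OC)c(OC)c2)C[C@@H](OC)C2(OCCO2)CC1=O | intermediate
22 | (4R,6R)-6-methoxy-4-[(2R)-1-oxo-1-(3,4,5-trimethoxyphenyl)propan-2-yl]-4-(prop-2-en-1-yl)cyclohexane-1,3-dione | C=CC[C@]1([C@@H](C)C(=O)c2cc(OC)c(OC)c(OC)c2)C[C@@H](OC)C(=O)CC1=O | intermediate
23 | (4R,6R)-4-[(1R,2R)-1-hydroxy-1-(3,4,5-trimethoxyphenyl)propan-2-yl]-6-methoxy-4-(prop-2-en-1-yl)cyclohexane-1,3-dione | C=CC[C@]1([C@@H](C)[C@@H](O)c2cc(OC)c(OC)c(OC)c2)C[C@@H](OC)C(=O)CC1=O | intermediate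
24 | (2R,3R,3aR,5R)-7a-hydroxy-5-methoxy-3-methyl-3a-(prop-2-en-1-yl)-2-(3,4,5-trimethoxyphenyl)hexahydro-1-benzofuran-6(2H)-one, both C7a epimers (cyclic hemiketal) | C=CC[C@]12C[C@@H](OC)C(=O)CC1(O)O[C@@H](c1cc(OC)c(OC)c(OC)c1)[C@@H]2C | intermediate (not isolated)
25 | (2R,3R,3aR,5R)-5-methoxy-3-methyl-3a-(prop-2-en-1-yl)-2-(3,4,5-trimethoxyphenyl)-3,3a,4,5-tetrahydro-1-benzofuran-6(2H)-one | C=CC[C@]12C[C@@H](OC)C(=O)C=C1O[C@@H](c1cc(OC)c(OC)c(OC)c1)[C@@H]2C | target

## Step count and risk

Total steps: 16. Longest linear sequence: 15 (steps 1–7 and 9–16; step 8 prepares the half ester 15 as a side branch).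

**Step 13 (key step).**
- What may go wrong: addition of the acyl radical to the fully substituted β-carbon of a twisted aryl enone may be slow, so that hydrogen transfer to the acyl radical or loss of CO competes. Facial discrimination at C3a by the remote methoxy group may be modest. Hydrogen transfer at C3 may be unselective; that last point can be repaired by base equilibration through the aryl ketone enolate.
- Fallback (sets out from 20, returns at 21): form the same C3a–C7a bond by a reductive aldehyde–enone cyclisation. Treating 20 with Bu3SnH and AIBN at high stannane concentration reduces the selenoester to the dioxolanyl acetaldehyde F1. SmI2 in THF with t-BuOH then couples the carbonyl carbon C7a with the enone β-carbon C3a through a chelated six-membered transition state, and the samarium enolate is protonated at C3, giving the hydroxy ketone F2. Dess–Martin oxidation of the C7a carbinol returns to 21.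

**Step 4.**
- What may go wrong: methyl transfer to the internal alkyne may be incomplete. The hindered, fully substituted alkenylmagnesium may be protonated on work-up before it is allylated. The strongly basic medium may move the new allyl double bond into conjugation.
- Fallback (sets out from 6, returns at 9): capture the organomagnesium with a fast electrophile and make the C3a–allyl bond by cross-coupling. The carbomagnesiation mixture from 6 is quenched with I2 to give the vinyl iodide F3, which can be freed from unreacted alkynol. A Stille coupling with allyltributylstannane (Pd(PPh3)4, CuI, DMF) under neutral conditions then gives 9.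

**Step 10.**
- What may go wrong: ketalisation of a ketone deactivated and hindered by the adjacent methoxy-bearing branch may stall, and forcing it with more Lewis acid risks epimerisation at C5 or scrambling of the enone geometry.
- Fallback (sets out from 17, returns at 22): mask C6 as a thioketal, which forms far more readily. Ethane-1,2-dithiol and BF3·OEt2 convert 17 into the dithiolane allyl ester F4. The conditions of steps 11 to 13 are then applied in the sulfur series, giving the dithiolane acid F5, the dithiolane selenoester F6 and the cyclised dithiaspiro ketone F7. Alkylative hydrolysis of F7 (MeI, CaCO3, aqueous MeCN) returns to 22.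

**Step 15.**
- What may go wrong: hydride delivery to the hindered aryl ketone may be slow or may not follow the Felkin–Anh course (chelation by the neighbouring enolate, or reaction through a cyclic hemiketal), so that the epimeric C2 carbinol is formed.
- Fallback (sets out from 22, returns at 25): the (1S)-hydroxy dione F8 from such a reduction is not discarded. It is closed by an intramolecular Mitsunobu reaction (PPh3, diisopropyl azodicarboxylate, THF), in which the vinylogous acid oxygen on C7a displaces the activated benzylic hydroxyl with inversion. Both carbinol epimers thus converge on 25, one by dehydration with retention (step 16), the other by displacement with inversion.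

## Further compounds

F1 | step 13 | {2-[(1R,3E)-1-methoxy-4-methyl-5-oxo-3-(prop-2-en-1-yl)-5-(3,4,5-trimethoxyphenyl)pent-3-en-1-yl]-1,3-dioxolan-2-yl}acetaldehyde | C=CC/C(C[C@@H](OC)C1(CC=O)OCCO1)=C(/C)C(=O)c1cc(OC)c(OC)c(OC)c1
F2 | step 13 | (2R)-2-[(8R,10R)-7-hydroxy-10-methoxy-8-(prop-2-en-1-yl)-1,4-dioxaspiro[4.5]decan-8-yl]-1-(3,4,5-trimethoxyphenyl)propan-1-one, both C7 epimers | C=CC[C@]1([C@@H](C)C(=O)c2cc(OC)c(OC)c(OC)c2)C[C@@H](OC)C2(OCCO2)CC1O
F3 | step 4 | (2Z,5R)-3-iodo-5-methoxy-2-methyl-6-(triphenylmethoxy)-1-(3,4,5-trimethoxyphenyl)hex-2-en-1-ol, both C1 epimers | I/C(C[C@@H](OC)COC(c1ccccc1)(c1ccccc1)c1ccccc1)=C(/C)C(O)c1cc(OC)c(OC)c(OC)c1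
F4 | step 10 | prop-2-en-1-yl {2-[(1R,3E)-1-methoxy-4-methyl-5-oxo-3-(prop-2-en-1-yl)-5-(3,4,5-trimethoxyphenyl)pent-3-en-1-yl]-1,3-dithiolan-2-yl}acetate | C=CC/C(C[C@@H](OC)C1(CC(=O)OCC=C)SCCS1)=C(/C)C(=O)c1cc(OC)c(OC)c(OC)c1
F5 | step 10 | {2-[(1R,3E)-1-methoxy-4-methyl-5-oxo-3-(prop-2-en-1-yl)-5-(3,4,5-trimethoxyphenyl)pent-3-en-1-yl]-1,3-dithiolan-2-yl}acetic acid | C=CC/C(C[C@@H](OC)C1(CC(=O)O)SCCS1)=C(/C)C(=O)c1cc(OC)c(OC)c(OC)c1
F6 | step 10 | Se-phenyl {2-[(1R,3E)-1-methoxy-4-methyl-5-oxo-3-(prop-2-en-1-yl)-5-(3,4,5-trimethoxyphenyl)pent-3-en-1-yl]-1,3-dithiolan-2-yl}ethaneselenoate | C=CC/C(C[C@@H](OC)C1(CC(=O)[Se]c2ccccc2)SCCS1)=C(/C)C(=O)c1cc(OC)c(OC)c(OC)c1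
F7 | step 10 | (8R,10R)-10-methoxy-8-[(2R)-1-oxo-1-(3,4,5-trimethoxyphenyl)propan-2-yl]-8-(prop-2-en-1-yl)-1,4-dithiaspiro[4.5]decan-7-one | C=CC[C@]1([C@@H](C)C(=O)c2cc(OC)c(OC)c(OC)c2)C[C@@H](OC)C2(SCCS2)CC1=O
F8 | step 15 | (4R,6R)-4-[(1S,2R)-1-hydroxy-1-(3,4,5-trimethoxyphenyl)propan-2-yl]-6-methoxy-4-(prop-2-en-1-yl)cyclohexane-1,3-dione | C=CC[C@]1([C@@H](C)[C@H](O)c2cc(OC)c(OC)c(OC)c2)C[C@@H](OC)C(=O)CC1=O
A1 | alternative 1 | 1,4-dimethoxy-1,3-bis(trimethylsilyloxy)buta-1,3-diene (double-bond geometry not defined) | COC=C(O[Si](C)(C)C)C=C(OC)O[Si](C)(C)C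
A2 | alternative 1 | 3-methylidenehex-5-en-2-one | CC(=O)C(=C)CC=C
A3 | alternative 1 | (4S,6R)-4-acetyl-3,6-dimethoxy-4-(prop-2-en-1-yl)cyclohex-2-en-1-one | C=CC[C@]1(C(C)=O)C[C@@H](OC)C(=O)C=C1OC
A4 | alternative 2 | (1S,2R)-1-[5-hydroxy-4-methoxy-2-(prop-2-en-1-yl)phenoxy]-1-(3,4,5-trimethoxyphenyl)propan-2-yl methanesulfonate | C=CCc1cc(OC)c(O)cc1O[C@@H](c1cc(OC)c(OC)c(OC)c1)[C@@H](C)OS(C)(=O)=O
A5 | alternative 2 | (2R,3R,3aS)-5-methoxy-3-methyl-3a-(prop-2-en-1-yl)-2-(3,4,5-trimethoxyphenyl)-3,3a-dihydro-1-benzofuran-6(2H)-one | C=CC[C@]12C=C(OC)C(=O)C=C1O[C@@H](c1cc(OC)c(OC)c(OC)c1)[C@@H]2C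
A6 | alternative 3 | 4-[(1R,2R)-1-hydroxy-1-(3,4,5-trimethoxyphenyl)propan-2-yl]-4-(prop-2-en-1-yl)cyclohexa-2,5-dien-1-one | C=CCC1(C=CC(=O)C=C1)[C@@H](C)[C@@H](O)c1cc(OC)c(OC)c(OC)c1
A7 | alternative 3 | (2R,3R,3aR,7aR)-3-methyl-3a-(prop-2-en-1-yl)-2-(3,4,5-trimethoxyphenyl)-3,3a,7,7a-tetrahydro-1-benzofuran-6(2H)-one | C=CC[C@]12C=CC(=O)C[C@H]1O[C@@H](c1cc(OC)c(OC)c(OC)c1)[C@@H]2C
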